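- At early times the autumn run at 5 °C makes target first: after 10.0 s it reads 29.3% of target against 2.2% of isomer of the product, and the isomer climbs later, to 21.7% after 50.0 s.
- The decision for the next run is what to do if you want target: which temperature to charge with 0.20 mM of free catalyst, which is half the autumn charge, and whether to stop at 2.5 min.

common to all: substrate 0.10 M; reagent 0.105 M

| charge | free catalyst | temperature | remark | time |
|---|---|---|---|---|
| autumn | 0.40 mM | 5 °C | run made earlier |  |
| zeta | 0.20 mM | 55 °C |  | 2.5 min |
| epsilon | 0.20 mM | 30 °C |  | 2.5 min |
| alpha | 0.20 mM | 5 °C |  | 2.5 min |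

autumn run (percent of the substrate charged)

| time / s | target / % | catalyst intermediate A / % | substrate / % | isomer of the product / % | catalyst intermediate B / % |
|---|---|---|---|---|---|
| 10.0 | 29.3 | 0.3 | 69.0 | 2.2 | 0 |
| 12.0 | 32.5 | 0.5 | 63.7 | 2.9 | 0.2 |
| 20.0 | 45.2 | 0.3 | 48.0 | 6.6 | 0 |
| 25.0 | 50.8 | 0.3 | 40.0 | 8.9 | 0.1 |
| 40.0 | 58.8 | 0 | 24.2 | 17.5 | 0 |
| 50.0 | 61.0 | 0 | 16.7 | 21.7 | 0 |

(readings scatter by 0.3 percentage points)

- which of these there is most of at the end, counted by the substrate in it, zeta (catalyst intermediate B / isomer of the product / target / catalyst intermediate A / substrate)
- which of these there is most of at the end, counted by the substrate in it, epsilon (catalyst intermediate B / isomer of the product / target / catalyst intermediate A / substrate)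
- which of these there is most of at the end, counted by the substrate in it, alpha (catalyst intermediate B / isomer of the product / target / catalyst intermediate A / substrate)
- amount of the one of these that there is most of at the end, in percent of the substrate charged, zeta
- amount of the one of these that there is most of at the end, in percent of the substrate charged, epsilon
- amount of the one of these that there is most of at the end, in percent of the substrate charged, alpha

- the earlier runs do not show what temperature does; that part of a forecast is a guess
- no earlier run changes the charge of free catalyst; that part of a forecast is a guess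

- The useful quantity is the turning time τ, the target present divided by the rate at which the isomer gains, which is the time the target would last at its present pace (a pseudo-first-order lifetime).
- Between 20.0 s and 50.0 s of the autumn run the isomer gains 15 percentage points while the mean of the two target readings at those times is 53.1%, so τ reads 105 s.
- No earlier run changes the catalyst, so you have to guess here: take the pace as proportional to the charge, which gives τ′ = 211 s for the new charge at 5 °C, the turning time at the new charge.
- The time 2.5 min is shorter than τ′, at 0.711 of a turning time, so my own rough reckoning for alpha, which takes the autumn mean of target as the amount being turned, is 37.7% of isomer, with target still ahead.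
- The earlier runs do not show temperature, but if warming shortens τ′, epsilon and zeta turn more of their target. So I would charge alpha, stay at 5 °C, and leave the time at 2.5 min.
- The forecast names isomer of the product at 95% in zeta, isomer of the product at 88% in epsilon, and target at 56% in alpha. For zeta it says “the isomer is nearly everything, unless the catalyst dies or an equilibrium limits it”.
- The flasks give target at 60.9% in alpha, isomer of the product at 55.2% in epsilon, and isomer of the product at 64.9% in zeta.

    catalyst intermediate B ⇌ by-product + catalyst intermediate C (K = 0.150 M, k = 40.0 s⁻¹, Ea = 59.0 kJ mol⁻¹, ΔH = −34.0 kJ mol⁻¹)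
    substrate + free catalyst → catalyst intermediate A (k = 320 L mol⁻¹ s⁻¹, Ea = 41.0 kJ mol⁻¹)
    catalyst intermediate C ⇌ free catalyst + target (K = 0.100 M, k = 34.0 s⁻¹, Ea = 66.0 kJ mol⁻¹, ΔH = 5.00 kJ mol⁻¹)
    reagent + catalyst intermediate A ⇌ catalyst intermediate B (K = 16.0 L mol⁻¹, k = 2300 L mol⁻¹ s⁻¹, Ea = 35.0 kJ mol⁻¹, ΔH = 19.0 kJ mol⁻¹)
    target + free catalyst ⇌ isomer of the product + free catalyst, rate k5*[free catalyst]*[target] forward; the back reaction follows from the equilibrium constant (K = 0.900, k = 120 L mol⁻¹ s⁻¹, Ea = 39.0 kJ mol⁻¹, ΔH = 11.0 kJ mol⁻¹)
    (constants at 5 °C)

- In zeta the isomer reads 63.6% after 1.25 min and 64.9% after 25.0 min, with 34.9% of target beside it at that later time. Your τ′ makes 25.0 min in alpha 7.11 turning times, and a one-way turning at that pace would leave 0.0818% of the target, but alpha then holds 52.5% of target against 47.3% of isomer.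

The runs were generated by integration from invented constants; the scatter is artificial.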